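Assumption: chain positions use carotenoid numbering (alkyne C7≡C8, then C9…C15, C15′…C10′), ring positions of 1–3 use aldehyde numbering (C1 bears CHO, C4 becomes the carbinol carbon), and step 1 is written for the pseudo-enantiomer of the cinchona amine that gives 4R.

**Retrosynthetic overview**
1. Target 17 is cut at C11=C12 (Wittig) into the C15 phosphonium salt 9 and the C12 trienal 15.
2. Salt 9 comes from diol 7 and ester 6, which is the palladium-catalysed adduct of terminal alkyne 4 and ethyl but-2-ynoate 5 (sets 9E).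
3. Alkyne 4 comes from hydroxy aldehyde 3 by one-carbon homologation; 3 comes from safranal 1 by enantioselective 1,6-addition of an oxygen nucleophile, the C–O bond that creates the only stereocentre.
4. Trienal 15 comes from dienal 14 (Wittig), made from vinyl iodide 12 and acrolein 13 (Heck); 12 comes from pent-4-yn-1-ol 10 (carboalumination).
5. No ring is formed: the cyclohexene ring of 1 is carried unchanged to 17.

**Step 1**
Reactants: 1 safranal (2,6,6-trimethylcyclohexa-1,3-diene-1-carbaldehyde)
Product: 3 (4R)-4-hydroxy-2,6,6-trimethylcyclohex-1-ene-1-carbaldehyde, via triethylsilyl ether 2 (not isolated)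
Conditions: Et3SiOH (4 equiv), 9-amino-9-deoxy-epi-quinidine or 9-amino-9-deoxy-epi-quinine (20 mol %, using the pseudo-enantiomer that gives (4R)-2), 2-nitrobenzoic acid (40 mol %), toluene (1 M), 0 °C, 48 h; then 1 M HCl, THF, 0 °C, 30 min
Reagents that add atoms: triethylsilanol, CC[Si](O)(CC)CC
Why: Proposed new method: an amine-catalysed enantioselective 1,6-oxa-Michael (δ-selective) addition of a silanol to a cyclic 2,4-dienal, in which the primary amine (a secondary amine cannot condense with this doubly flanked aldehyde) forms a vinylogous iminium ion whose β-carbon is tetrasubstituted so that only the δ-carbon C4 is open, the carboxylate/quinuclidinium pair hydrogen-bonds the acidic Et3SiOH and delivers its oxygen to the Si face of C4 to set 4R, γ-protonation of the dienamine and hydrolysis release 2, and the acid quench cuts the Si–O bond without touching the C–O bond; the closest known reaction types are the amine-catalysed δ-sulfa-Michael addition of thiols to cyclic dienones through vinylogous iminium ions and the iminium-catalysed β-oxa-Michael addition of oximes to enals.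

**Step 2**
Reactants: 3 (4R)-4-hydroxy-2,6,6-trimethylcyclohex-1-ene-1-carbaldehyde
Product: 4 (1R)-4-ethynyl-3,5,5-trimethylcyclohex-3-en-1-ol
Conditions: dimethyl (1-diazo-2-oxopropyl)phosphonate (1.5 equiv), K2CO3 (2.5 equiv), MeOH, 0 °C → rt, 16 h
Reagents that add atoms: dimethyl (1-diazo-2-oxopropyl)phosphonate, CC(=O)C(=[N+]=[N-])P(=O)(OC)OC
Why: The Ohira–Bestmann form of the Seyferth–Gilbert homologation converts the non-enolisable aldehyde into the terminal alkyne through a diazoalkene and alkylidene carbene under mild carbonate conditions, and the free hydroxyl is too poor a leaving group to be eliminated, so the stereocentre is kept.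

**Step 3**
Reactants: 4 (1R)-4-ethynyl-3,5,5-trimethylcyclohex-3-en-1-ol; 5 ethyl but-2-ynoate
Product: 6 ethyl (2E)-5-[(4R)-4-hydroxy-2,6,6-trimethylcyclohex-1-en-1-yl]-3-methylpent-2-en-4-ynoate
Conditions: 5 (1.2 equiv), Pd(OAc)2 (3 mol %), tris(2,6-dimethoxyphenyl)phosphine (3 mol %), THF, rt, 12 h
Reagents that add atoms: none
Why: In the Trost palladium-catalysed alkyne–alkyne cross-addition the alkynylpalladium hydride from donor 4 adds syn across the electron-poor alkyne 5 with the alkynyl group going to the β-carbon, which gives the 9E enynoate (alkynyl trans to the ester) directly.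

**Step 4**
Reactants: 6 ethyl (2E)-5-[(4R)-4-hydroxy-2,6,6-trimethylcyclohex-1-en-1-yl]-3-methylpent-2-en-4-ynoate
Product: 7 (1R)-4-[(3E)-5-hydroxy-3-methylpent-3-en-1-yn-1-yl]-3,5,5-trimethylcyclohex-3-en-1-ol
Conditions: i-Bu2AlH (3.5 equiv), CH2Cl2, −78 → 0 °C; aq. potassium sodium tartrate
Reagents that add atoms: none
Why: 1,2-Reduction of the conjugated ester by i-Bu2AlH gives the primary allylic alcohol without touching the enyne or its 9E geometry.

**Step 5**
Reactants: 7 (1R)-4-[(3E)-5-hydroxy-3-methylpent-3-en-1-yn-1-yl]-3,5,5-trimethylcyclohex-3-en-1-ol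
Product: 9 tributyl{(2E)-5-[(4R)-4-hydroxy-2,6,6-trimethylcyclohex-1-en-1-yl]-3-methylpent-2-en-4-yn-1-yl}phosphonium bromide, via allylic bromide 8 (not isolated)
Conditions: NBS (1.2 equiv), Me2S (1.4 equiv), CH2Cl2, −20 → 0 °C; aqueous wash; then PBu3 (1.1 equiv), EtOAc, rt, 12 h
Reagents that add atoms: N-bromosuccinimide, BrN1C(=O)CCC1=O; tributylphosphine, CCCCP(CCCC)CCCC
Why: The Corey–Kim halogenation replaces only the allylic hydroxyl (SN2 attack of bromide on the alkoxysulfonium ion, 9E retained, secondary alcohol untouched) and SN2 quaternisation of PBu3 by the primary allylic bromide gives the salt.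

**Step 6**
Reactants: 10 pent-4-yn-1-ol
Product: 12 (4E)-5-iodo-4-methylpent-4-en-1-ol, via alkenylalane 11 (not isolated)
Conditions: AlMe3 (3 equiv), Cp2ZrCl2 (0.25 equiv), CH2Cl2, 0 °C → rt, 16 h; then I2 (1.2 equiv), THF, −30 → 0 °C; aq. K2CO3
Reagents that add atoms: trimethylaluminium, C[Al](C)C; iodine, II
Why: The Negishi zirconium-catalysed carboalumination adds methyl and aluminium syn across the alkyne with aluminium on the terminal carbon, and iodinolysis with retention fixes the E trisubstituted alkene (13′E of the target).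

**Step 7**
Reactants: 12 (4E)-5-iodo-4-methylpent-4-en-1-ol; 13 acrolein (prop-2-enal)
Product: 14 (2E,4E)-8-hydroxy-5-methylocta-2,4-dienal
Conditions: 13 (3 equiv), Pd(OAc)2 (5 mol %), Bu4NCl (1 equiv), NaHCO3 (2.5 equiv), DMF, 40 °C, 6 h
Reagents that add atoms: none
Why: In the Heck reaction under Jeffery conditions oxidative addition proceeds with retention, insertion occurs at the CH2 terminus of acrolein and syn β-hydride elimination gives the new E double bond (15E).

**Step 8**
Reactants: 14 (2E,4E)-8-hydroxy-5-methylocta-2,4-dienal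
Product: 15 (2E,4E,6E)-10-hydroxy-2,7-dimethyldeca-2,4,6-trienal
Conditions: Ph3P=C(Me)CHO (1.3 equiv), toluene, 90 °C, 12 h
Reagents that add atoms: 2-(triphenylphosphoranylidene)propanal, CC(C=O)=P(c1ccccc1)(c1ccccc1)c1ccccc1
Why: The Wittig reaction of the stabilised formyl ylide is E-selective (13E), and the α-methyl enal product is too unreactive to be homologated a second time.

**Step 9**
Reactants: 9 tributyl{(2E)-5-[(4R)-4-hydroxy-2,6,6-trimethylcyclohex-1-en-1-yl]-3-methylpent-2-en-4-yn-1-yl}phosphonium bromide; 15 (2E,4E,6E)-10-hydroxy-2,7-dimethyldeca-2,4,6-trienal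
Product: 17 (1R)-4-[(3E,5E,7E,9E,11E)-15-hydroxy-3,7,12-trimethylpentadeca-3,5,7,9,11-pentaen-1-yn-1-yl]-3,5,5-trimethylcyclohex-3-en-1-ol, via phosphorus ylide 16 (not isolated)
Conditions: NaOMe (2.5 equiv), CH2Cl2, 0 °C → rt, 3 h, Ar, dark
Reagents that add atoms: none
Why: The Wittig reaction of an allylic trialkylphosphonium ylide is E-selective for the new C11=C12 bond, the tributyl ylide is chosen because it is less prone than a triphenyl ylide to scramble the neighbouring 9E bond, both free hydroxyls are tolerated and the stereocentre is not involved.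

**Compound list**
1 | safranal (2,6,6-trimethylcyclohexa-1,3-diene-1-carbaldehyde) | CC1=C(C=O)C(C)(C)CC=C1 | starting material
2 | (4R)-2,6,6-trimethyl-4-(triethylsilyloxy)cyclohex-1-ene-1-carbaldehyde | CC1=C(C=O)C(C)(C)C[C@H](O[Si](CC)(CC)CC)C1 | intermediate
3 | (4R)-4-hydroxy-2,6,6-trimethylcyclohex-1-ene-1-carbaldehyde | CC1=C(C=O)C(C)(C)C[C@H](O)C1 | intermediate
4 | (1R)-4-ethynyl-3,5,5-trimethylcyclohex-3-en-1-ol | CC1=C(C#C)C(C)(C)C[C@H](O)C1 | intermediate
5 | ethyl but-2-ynoate | CC#CC(=O)OCC | starting material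
6 | ethyl (2E)-5-[(4R)-4-hydroxy-2,6,6-trimethylcyclohex-1-en-1-yl]-3-methylpent-2-en-4-ynoate | CC1=C(C#C/C(C)=C/C(=O)OCC)C(C)(C)C[C@H](O)C1 | intermediate
7 | (1R)-4-[(3E)-5-hydroxy-3-methylpent-3-en-1-yn-1-yl]-3,5,5-trimethylcyclohex-3-en-1-ol | CC1=C(C#C/C(C)=C/CO)C(C)(C)C[C@H](O)C1 | intermediate
8 | (1R)-4-[(3E)-5-bromo-3-methylpent-3-en-1-yn-1-yl]-3,5,5-trimethylcyclohex-3-en-1-ol | CC1=C(C#C/C(C)=C/CBr)C(C)(C)C[C@H](O)C1 | intermediate
9 | tributyl{(2E)-5-[(4R)-4-hydroxy-2,6,6-trimethylcyclohex-1-en-1-yl]-3-methylpent-2-en-4-yn-1-yl}phosphonium bromide | CC1=C(C#C/C(C)=C/C[P+](CCCC)(CCCC)CCCC)C(C)(C)C[C@H](O)C1.[Br-] | intermediate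
10 | pent-4-yn-1-ol | C#CCCCO | starting material
11 | dimethylaluminium (4E)-5-(dimethylalumanyl)-4-methylpent-4-en-1-olate | C[Al](C)/C=C(\C)CCCO[Al](C)C | intermediate
12 | (4E)-5-iodo-4-methylpent-4-en-1-ol | I/C=C(\C)CCCO | intermediate
13 | acrolein (prop-2-enal) | C=CC=O | starting material
14 | (2E,4E)-8-hydroxy-5-methylocta-2,4-dienal | O=C/C=C/C=C(\C)CCCO | intermediate
15 | (2E,4E,6E)-10-hydroxy-2,7-dimethyldeca-2,4,6-trienal | O=C/C(C)=C/C=C/C=C(\C)CCCO | intermediate
16 | tributyl{(2E)-5-[(4R)-4-hydroxy-2,6,6-trimethylcyclohex-1-en-1-yl]-3-methylpent-2-en-4-yn-1-ylidene}phosphorane | CC1=C(C#C/C(C)=C/C=P(CCCC)(CCCC)CCCC)C(C)(C)C[C@H](O)C1 | intermediate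
17 | (1R)-4-[(3E,5E,7E,9E,11E)-15-hydroxy-3,7,12-trimethylpentadeca-3,5,7,9,11-pentaen-1-yn-1-yl]-3,5,5-trimethylcyclohex-3-en-1-ol (CNP0344116.1) | CC1=C(C#C/C(C)=C/C=C/C(C)=C/C=C/C=C(\C)CCCO)C(C)(C)C[C@H](O)C1 | target

**Totals**
Total step count: 9. Longest linear sequence: 6 steps (1 → 3 → 4 → 6 → 7 → 9 → 17; steps 1–5 and 9). No protecting-group steps are used.

**Three steps most likely to fail**

Step 1 (the proposed new reaction). The addition is close to thermoneutral and reversible; the reverse elimination is the known way safranal arises from this hydroxy aldehyde on heating. Iminium formation with the hindered aldehyde is slow, and the stereocentre is created far from the catalyst nitrogen. The reaction must therefore be run cold, with excess silanol, and quenched before equilibration erodes the ee. Fallback with known chemistry, setting out from 1 and coming back at 3: Jacobsen–Katsuki epoxidation of the cis-disubstituted γ,δ-alkene of 1 with the enantiomer of N,N′-bis(3,5-di-tert-butylsalicylidene)-1,2-cyclohexanediaminomanganese chloride (trivalent manganese) that gives the required sense, NaOCl and 4-phenylpyridine N-oxide in CH2Cl2 at 0 °C. This gives the vinyl epoxide (1R,6S)-2,4,4-trimethyl-7-oxabicyclo[4.1.0]hept-2-ene-3-carbaldehyde F1. Tsuji–Shimizu hydrogenolysis of F1 (Pd2(dba)3, PBu3, HCO2H/Et3N, dioxane, rt; zerovalent palladium) cleaves only the allylic C–O bond and leaves the C4–O bond and its configuration, giving 3.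

Step 2. The aldehyde is flanked by a gem-dimethyl carbon and a methyl-bearing alkene carbon, so addition of the diazophosphonate anion may be slow, and prolonged base could start vinylogous elimination toward a safranal-type diene. Fallback, setting out from 2 (isolated by omitting the acid quench of step 1) and coming back at 4: Corey–Fuchs dibromo-olefination (CBr4, PPh3, CH2Cl2, 0 °C; the silyl ether protects the alcohol from bromination) gives {[(1R)-4-(2,2-dibromoethenyl)-3,5,5-trimethylcyclohex-3-en-1-yl]oxy}triethylsilane F2. Treatment with n-BuLi (2.2 equiv, THF, −78 °C; aq. NH4Cl) gives, by Fritsch–Buttenberg–Wiechell rearrangement, {[(1R)-4-ethynyl-3,5,5-trimethylcyclohex-3-en-1-yl]oxy}triethylsilane F3. Brief treatment with 1 M HCl in THF at 0 °C removes the silyl group and gives 4.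

Step 9. The new C11=C12 bond may form as an E/Z mixture, and the carbanion of the ylide is conjugated with the C9=C10 bond next to the alkyne, where 9E to 9Z isomerisation is thermodynamically favourable. Fallback with reversed polarity, which puts the carbanion on the non-acetylenic half; it sets out from 7 and 15 and comes back at 17. MnO2 (CH2Cl2, rt) oxidises only the allylic hydroxyl of 7 to (2E)-5-[(4R)-4-hydroxy-2,6,6-trimethylcyclohex-1-en-1-yl]-3-methylpent-2-en-4-ynal F4. NaBH4 (MeOH, 0 °C) reduces 15 to (2E,4E,6E)-2,7-dimethyldeca-2,4,6-triene-1,10-diol F5, whose allylic hydroxyl alone reacts with PPh3·HBr (MeOH, rt) to give [(2E,4E,6E)-10-hydroxy-2,7-dimethyldeca-2,4,6-trien-1-yl]triphenylphosphonium bromide F6. NaOMe in CH2Cl2 converts F6 into [(2E,4E,6E)-10-hydroxy-2,7-dimethyldeca-2,4,6-trien-1-ylidene]triphenylphosphorane F7, which condenses with F4 to give 17. Any hindered 11Z isomer is relaxed to 11E by brief warming in the dark, without a carbanion ever sitting next to the 9E bond.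

**Further compounds**
F1 | step 1 | (1R,6S)-2,4,4-trimethyl-7-oxabicyclo[4.1.0]hept-2-ene-3-carbaldehyde | CC1=C(C=O)C(C)(C)C[C@@H]2O[C@H]12
F2 | step 2 | {[(1R)-4-(2,2-dibromoethenyl)-3,5,5-trimethylcyclohex-3-en-1-yl]oxy}triethylsilane | CC1=C(C=C(Br)Br)C(C)(C)C[C@H](O[Si](CC)(CC)CC)C1
F3 | step 2 | {[(1R)-4-ethynyl-3,5,5-trimethylcyclohex-3-en-1-yl]oxy}triethylsilane | CC1=C(C#C)C(C)(C)C[C@H](O[Si](CC)(CC)CC)C1
F4 | step 9 | (2E)-5-[(4R)-4-hydroxy-2,6,6-trimethylcyclohex-1-en-1-yl]-3-methylpent-2-en-4-ynal | CC1=C(C#C/C(C)=C/C=O)C(C)(C)C[C@H](O)C1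
F5 | step 9 | (2E,4E,6E)-2,7-dimethyldeca-2,4,6-triene-1,10-diol | OC/C(C)=C/C=C/C=C(\C)CCCO
F6 | step 9 | [(2E,4E,6E)-10-hydroxy-2,7-dimethyldeca-2,4,6-trien-1-yl]triphenylphosphonium bromide | OCCC/C(C)=C/C=C/C=C(\C)C[P+](c1ccccc1)(c1ccccc1)c1ccccc1.[Br-]
F7 | step 9 | [(2E,4E,6E)-10-hydroxy-2,7-dimethyldeca-2,4,6-trien-1-ylidene]triphenylphosphorane | OCCC/C(C)=C/C=C/C=C(\C)C=P(c1ccccc1)(c1ccccc1)c1ccccc1
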